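A small charge of free catalyst, 0.44 mM, has to carry 0.40 M of substrate in the cedar flask, so each catalyst molecule counts.

- cedar: substrate 0.40 M; gas phase 90 mM (held); free catalyst 0.44 mM; impurity 0.19 mM; the very flask that is asked about, followed so far
- flask: substrate 0.40 M; gas phase 90 mM (held); free catalyst 0.44 mM; impurity 0.19 mM; time 4.0 min

- cedar (time / s: target / %): 15.0: 14.0; 30.0: 26.0; 40.0: 30.5; 60.0: 35.6; 80.0: 38.4

(standard deviation of a reading: 1 percentage point)

- at the start none of the gas is dissolved
- steps under discussion: gas phase <-> dissolved gas; substrate + dissolved gas + free catalyst <-> free catalyst + target; free catalyst + impurity -> spent catalyst A; free catalyst -> spent catalyst B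

- the target standing at 4.0 min, as a percentage of the substrate charged
- the change that raises the amount of target at 4.0 min, in percent of the substrate charged most ("none" if none brings more than 2 percentage points) (Sunday's / Friday's / Saturday's / none)
- amount of target at 4.0 min, in percent of the substrate charged, after Saturday's

- Sunday's: doubling the saturation concentration of gas phase, all else as stated
- Friday's: doubling the transfer coefficient of the gas phase, all else as stated
- Saturday's: doubling the amount of free catalyst, all else as stated

*Follow one molecule of free catalyst in this flask. What forks does it meet?*
Two ways out of the working round: it meets impurity and becomes spent catalyst A, or it decays to spent catalyst B.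

*How many take the first way?*
Impurity takes catalyst one for one. Its charge over the catalyst's gives 43.2 %, and that share of the catalyst charge lost to impurity is the toll. That leaves 0.250 mM to work.

*You assume the impurity gets used up. Can the cedar run show that?*
No. The toll holds if impurity is used up before the catalyst's own decay ends the contest, and I take that as a bet.

*Where does the target stop?*
The last equal time steps add 5.1 percentage points, then 2.8 points, a ratio of 0.549. Summing that shrinking tail gives 41.8 %, a loose reading, since each point carries a scatter of 1 point.

*Which change?*
Saturday's cuts the toll to 21.6 % and gives 2.76 times the working catalyst, but those molecules share the same gas supply. Sunday's doubles the gas each survivor can draw on, so I lean to Sunday's.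

The forecast, a little above my figure, gives 43 %, 60 % after Saturday's, and Sunday's: “Sunday's is the safest choice”.

The flask gives 38.1 %, 57.7 % after Saturday's, and Sunday's as the best change, worth 25 points.

    gas phase ⇌ dissolved gas, rate k1*(csat - [dissolved gas]) (kL = 0.0918 s⁻¹)
    substrate + dissolved gas + free catalyst ⇌ free catalyst + target (K = 96.4 L mol⁻¹, k = 3160 L² mol⁻² s⁻¹)
    free catalyst + impurity → spent catalyst A (k = 5710 L mol⁻¹ s⁻¹)
    free catalyst → spent catalyst B (k = 0.0539 s⁻¹)

At 4.00 min free catalyst in this flask stands at 0 % with 61.9 % of the substrate unused; spent catalyst A holds 43.2 %, the toll, and spent catalyst B 56.8 %. Without the loss to spent catalyst B the flask gives 89.7 % instead of 38.1 %. The neighbour charged with 7.5 × 10⁻⁴ M of free catalyst has a toll of 25.3 %, and spent catalyst A stands there at 25.3 %, with 53.8 % of target.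

The data come from a simulation on assumed constants; the scatter is artificial.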